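The readings were computed on assumed constants, noise included.

The alder run began with a leftover: at 30.0 min, 21.1% of its starting material stood neither as intermediate nor as target, and I wanted to know what that share was doing.

| flask | starting material | coupling partner | remark | time |
|---|---|---|---|---|
| alder | 0.050 M | 1 equiv | run made earlier |  |
| birch | 0.070 M | 1 equiv | run made earlier |  |
| ash | 0.11 M | 1 equiv | run made earlier |  |
| north-east | 0.050 M | 1.00 equiv | one stirred flow tank at steady state, fed with the mixture as stated, mean residence time 30 min |  |
| west | 0.050 M | 1.00 equiv (fed, over 24.0 min) | a stirred flask in which coupling partner is dosed at a steady rate over 24.0 min without added volume, worked up at 30 min | 30 min |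
| north-west | 0.050 M | 1.00 equiv | a closed flask charged with all of it at once and left for 30 min | 30 min |
| south | 0.050 M (fed, over 24.0 min) | 1.00 equiv | a stirred flask in which starting material is dosed at a steady rate over 24.0 min without added volume, worked up at 30 min | 30 min |

| run | time / min | intermediate / % | target / % |
|---|---|---|---|
| alder | 2.50 | 38.4 | 0.1 |
| alder | 8.00 | 66.3 | 1.8 |
| alder | 15.0 | 74.9 | 0.9 |
| alder | 20.0 | 77.1 | 1.3 |
| alder | 30.0 | 77.7 | 1.2 |
| birch | 5.00 | 63.5 | 1.8 |
| birch | 10.0 | 76.4 | 0.6 |
| birch | 15.0 | 79.0 | 0.5 |
| birch | 20.0 | 81.1 | 1.6 |
| birch | 25.0 | 81.5 | 0.5 |
| ash | 2.00 | 53.6 | 0.5 |
| ash | 4.00 | 69.5 | 0.3 |
| ash | 6.00 | 76.1 | 0.7 |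
| ash | 12.0 | 83.0 | 0 |
| ash | 25.0 | 82.9 | 1.2 |

(readings scatter by 0.5 percentage points)

1. the set-up with the highest amount of intermediate at the outlet or at the end, in percent of the starting material put in ("none" if the first two lie within 2 percentage points) (north-east / west / north-west / south / none)
2. amount of intermediate at the outlet or at the end, in percent of the starting material put in, north-east
3. amount of intermediate at the outlet or at the end, in percent of the starting material put in, west
4. amount of intermediate at the outlet or at the end, in percent of the starting material put in, north-west
5. amount of intermediate at the outlet or at the end, in percent of the starting material put in, south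

- the stated concentrations are those of everything mixed, before any reaction; amounts are the same in each set-up
- the numbers in the tables scatter with a standard deviation of 0.5 percentage points
- the feed brings no volume worth counting
- the earlier runs were made in a closed, stirred flask

I took the alder flask, which has the recipe of north-west, in slow motion. For the first minutes I treated the coupling as second order with equal amounts, so the reading at 2.50 min gave a rate constant of 4.99 M⁻¹ min⁻¹ and a coupling time, one over that constant times the concentration, of 4.01 min; after any time the share coupled is that time over itself plus the coupling time. For the middle, this gave 78.9% at 15.0 min, where the alder reading was 74.9% intermediate, a gap of 4 percentage points. At 30.0 min it gave 88.2% against 77.7%, a gap of 11 points. Target stayed near 1.2% meanwhile, so I read the growing gap as intermediate slipping through target into something unseen. The growth of the gap per minute, divided by the mean intermediate, I call the leak constant, read as 0.00568 min⁻¹.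

For the end, I looked for the crossing, where coupling, rate constant times [starting material][coupling partner], falls to the leak, leak constant times [intermediate]. On the alder recipe it comes at about 26.1 min, earlier than the 30 min asked, so I took north-west as just past a flat crest, near the alder reading. West and south hold their whole charge for 6.00 min, against a coupling time of 4.01 min, so I placed them below it. The tank came out by my reckoning at 59.4%.

The forecast named north-west, with 65.3% (63% to 67.5%) for north-east, 73% for west, 77.5% for north-west and 73% for south, on the ground that “this looks like a reversible coupling”. My tank figure is lower than its 65.3%, and my reading of the stop differs.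

The flasks gave north-west as best, with 77.9%, against 60.5% for north-east, 72.7% for west and 72.7% for south.

    starting material + coupling partner → intermediate + by-product (k = 5.28 M⁻¹ min⁻¹)
    intermediate → target (k = 0.00537 min⁻¹)
    target → over-reaction product (k = 0.429 min⁻¹)

With the 11% of each charge that north-west held at 30 min, my constants as read from the alder run put coupling over leak at 0.708, which is my estimate, while the flask's own ratio of intermediate made to intermediate used up at 30.0 min was 0.794, so that both stand under one and north-west lay past the crossing. A further flask like north-west, with 1.70 equiv of coupling partner, kept 0.16% of its starting material, the limiting reagent, and 41% of its coupling partner. My constants as read put coupling over leak in that flask at 0.0574, the constants of the scheme put it at 0.0643, and that flask ended with 12.2% over-reaction product and 86.5% intermediate.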